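## Retrosynthetic overview

1. Target 14 comes from the cis permethyl ether 12 by global O‑demethylation, during which acid equilibrates C2 from cis to the more stable trans ring.
2. The (E)‑stilbene of 12 comes from a Heck coupling of the C6 aryl bromide 10 with 3,4‑dimethoxystyrene.
3. The dihydrofuran ring (C2–C3 bond) is the only ring built. It comes from an enantioselective Rh(II) donor/donor‑carbene insertion into the benzylic ether C–H of a diaryldiazomethane made from hydrazone 8.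
4. Hydrazone 8 comes from the 2‑benzyloxy‑6‑methoxy‑4‑bromobenzophenone 7, made by chelation‑controlled mono‑demethylation and O‑benzylation of the 2,6‑dimethoxy ketone 4.
5. Ketone 4 comes from 4‑bromo‑2,6‑dimethoxybenzaldehyde and a 3,5‑dimethoxyphenyl Grignard reagent, followed by oxidation. All four benzene rings are bought.

In step 6 Rh2(PTAD)4 is taken as whichever antipode delivers the (2R,3S)‑cis insertion product 10; chiral HPLC/ECD on 10 shows the sense for this substrate, and both catalyst antipodes are commercial.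

## Route

**Step 1**
Reactants: 1 4‑bromo‑2,6‑dimethoxybenzaldehyde; 2 (3,5‑dimethoxyphenyl)magnesium chloride (commercial 1.0 M solution in THF)
Product: 3 rac‑(4‑bromo‑2,6‑dimethoxyphenyl)(3,5‑dimethoxyphenyl)methanol
Conditions: THF, 0 °C → rt; sat. aq NH4Cl
Reagents that add atoms: none
Why: Grignard 1,2‑addition to the aldehyde is fast at 0 °C and leaves the aryl bromide untouched; the new carbinol centre is racemic and is erased in step 2.

**Step 2**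
Reactants: 3 rac‑(4‑bromo‑2,6‑dimethoxyphenyl)(3,5‑dimethoxyphenyl)methanol
Product: 4 (4‑bromo‑2,6‑dimethoxyphenyl)(3,5‑dimethoxyphenyl)methanone
Conditions: Dess–Martin periodinane (1.3 equiv), CH2Cl2, rt
Reagents that add atoms: none
Why: Dess–Martin oxidation converts the hindered, electron‑rich benzhydrol into the benzophenone under near‑neutral conditions without touching the aryl bromide or the methyl ethers.

**Step 3**
Reactants: 4 (4‑bromo‑2,6‑dimethoxyphenyl)(3,5‑dimethoxyphenyl)methanone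
Product: 5 (4‑bromo‑2‑hydroxy‑6‑methoxyphenyl)(3,5‑dimethoxyphenyl)methanone
Conditions: BCl3 (1.2 equiv, 1 M in CH2Cl2), CH2Cl2, −78 → 0 °C; H2O
Reagents that add atoms: none
Why: Chelation‑controlled Lewis‑acid ether cleavage, in which BCl3 bound to the ketone removes only one ortho methoxy group through a six‑membered boron chelate that then deactivates the second ortho ether, while the remote 3,5‑dimethoxy ring is never activated.

**Step 4**
Reactants: 5 (4‑bromo‑2‑hydroxy‑6‑methoxyphenyl)(3,5‑dimethoxyphenyl)methanone; 6 4‑(chloromethyl)‑1,2‑dimethoxybenzene (3,4‑dimethoxybenzyl chloride)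
Product: 7 {4‑bromo‑2‑[(3,4‑dimethoxyphenyl)methoxy]‑6‑methoxyphenyl}(3,5‑dimethoxyphenyl)methanone
Conditions: K2CO3 (2 equiv), NaI (10 mol%), DMF, 60 °C
Reagents that add atoms: none
Why: Williamson ether synthesis in which the phenoxide displaces the activated benzylic chloride (Finkelstein‑assisted), installing the OCH2Ar group whose C–H bond is inserted in step 6.

**Step 5**
Reactants: 7 {4‑bromo‑2‑[(3,4‑dimethoxyphenyl)methoxy]‑6‑methoxyphenyl}(3,5‑dimethoxyphenyl)methanone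
Product: 8 [{4‑bromo‑2‑[(3,4‑dimethoxyphenyl)methoxy]‑6‑methoxyphenyl}(3,5‑dimethoxyphenyl)methylidene]hydrazine (E/Z mixture)
Conditions: N2H4·H2O (20 equiv), AcOH (cat.), n‑BuOH, 120 °C, sealed tube
Reagents that add atoms: hydrazine (used as the monohydrate), NN
Why: Acid‑catalysed condensation of the ketone with a large excess of hydrazine gives the N‑unsubstituted hydrazone, the excess and temperature overcoming the di‑ortho‑substituted carbonyl and suppressing azine formation (both C=N isomers give the same diazo compound).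

**Step 6**
Reactants: 8 [{4‑bromo‑2‑[(3,4‑dimethoxyphenyl)methoxy]‑6‑methoxyphenyl}(3,5‑dimethoxyphenyl)methylidene]hydrazine
Product: 10 (2R,3S)‑6‑bromo‑2‑(3,4‑dimethoxyphenyl)‑3‑(3,5‑dimethoxyphenyl)‑4‑methoxy‑2,3‑dihydro‑1‑benzofuran (2,3‑cis), via diaryldiazomethane 9 (not isolated)
Conditions: MnO2 (8 equiv), Rh2(PTAD)4 (1 mol%; the antipode that gives (2R,3S)‑10), MeCN, 0 °C
Reagents that add atoms: none
Why: MnO2 dehydrogenates the hydrazone to the donor/donor diazo compound, whose Rh(II) carbene undergoes enantioselective intramolecular 1,5‑C–H insertion into the benzylic C–H alpha to oxygen (far more reactive than the OCH3 C–H bonds), the chiral carboxylate pocket setting C3 as S and the insertion transition state placing both aryl groups cis so that C2 is R.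

**Step 7**
Reactants: 10 (2R,3S)‑6‑bromo‑2‑(3,4‑dimethoxyphenyl)‑3‑(3,5‑dimethoxyphenyl)‑4‑methoxy‑2,3‑dihydro‑1‑benzofuran; 11 4‑ethenyl‑1,2‑dimethoxybenzene (3,4‑dimethoxystyrene)
Product: 12 (2R,3S)‑2‑(3,4‑dimethoxyphenyl)‑3‑(3,5‑dimethoxyphenyl)‑6‑[(E)‑2‑(3,4‑dimethoxyphenyl)ethenyl]‑4‑methoxy‑2,3‑dihydro‑1‑benzofuran (2,3‑cis)
Conditions: Pd(OAc)2 (5 mol%), P(o‑tol)3 (10 mol%), Et3N (3 equiv), DMF, 100 °C
Reagents that add atoms: none
Why: Mizoroki–Heck coupling of the unhindered aryl bromide with the terminal styrene gives the (E)‑stilbene by syn‑insertion and syn‑β‑hydride elimination, and the amine base is too weak to epimerise C2 or C3.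

**Step 8**
Reactants: 12 (2R,3S)‑2‑(3,4‑dimethoxyphenyl)‑3‑(3,5‑dimethoxyphenyl)‑6‑[(E)‑2‑(3,4‑dimethoxyphenyl)ethenyl]‑4‑methoxy‑2,3‑dihydro‑1‑benzofuran
Product: 14 (2S,3S)‑2‑(3,4‑dihydroxyphenyl)‑3‑(3,5‑dihydroxyphenyl)‑6‑[(E)‑2‑(3,4‑dihydroxyphenyl)ethenyl]‑2,3‑dihydro‑1‑benzofuran‑4‑ol (target, 2,3‑trans), via cis‑heptaphenol 13 (not isolated)
Conditions: BBr3 (15 equiv), CH2Cl2, −78 °C → rt, 16 h, Ar; ice/H2O; reverse‑phase purification
Reagents that add atoms: none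
Why: BBr3 cleaves all seven aryl methyl ethers, and the acidic medium reversibly ionises the C2–O bond (benzylic cation/para‑quinone methide stabilised by the 4‑oxygen of the C2 aryl group) so that reclosure gives the thermodynamically preferred 2,3‑trans ring, inverting C2 from R to S while the non‑ionisable C3 stays S.

## Compound list

1 | 4‑bromo‑2,6‑dimethoxybenzaldehyde | O=Cc1c(OC)cc(Br)cc1OC | starting material
2 | (3,5‑dimethoxyphenyl)magnesium chloride | COc1cc(OC)cc([Mg]Cl)c1 | starting material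
3 | rac‑(4‑bromo‑2,6‑dimethoxyphenyl)(3,5‑dimethoxyphenyl)methanol | COc1cc(OC)cc(C(O)c2c(OC)cc(Br)cc2OC)c1 | intermediate
4 | (4‑bromo‑2,6‑dimethoxyphenyl)(3,5‑dimethoxyphenyl)methanone | COc1cc(OC)cc(C(=O)c2c(OC)cc(Br)cc2OC)c1 | intermediate
5 | (4‑bromo‑2‑hydroxy‑6‑methoxyphenyl)(3,5‑dimethoxyphenyl)methanone | COc1cc(OC)cc(C(=O)c2c(O)cc(Br)cc2OC)c1 | intermediate
6 | 4‑(chloromethyl)‑1,2‑dimethoxybenzene | COc1ccc(CCl)cc1OC | starting material
7 | {4‑bromo‑2‑[(3,4‑dimethoxyphenyl)methoxy]‑6‑methoxyphenyl}(3,5‑dimethoxyphenyl)methanone | COc1cc(OC)cc(C(=O)c2c(OCc3ccc(OC)c(OC)c3)cc(Br)cc2OC)c1 | intermediate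
8 | [{4‑bromo‑2‑[(3,4‑dimethoxyphenyl)methoxy]‑6‑methoxyphenyl}(3,5‑dimethoxyphenyl)methylidene]hydrazine (E/Z mixture) | COc1cc(OC)cc(C(=NN)c2c(OCc3ccc(OC)c(OC)c3)cc(Br)cc2OC)c1 | intermediate
9 | 5‑bromo‑2‑[diazo(3,5‑dimethoxyphenyl)methyl]‑1‑[(3,4‑dimethoxyphenyl)methoxy]‑3‑methoxybenzene | COc1cc(OC)cc(C(=[N+]=[N-])c2c(OCc3ccc(OC)c(OC)c3)cc(Br)cc2OC)c1 | intermediate (not isolated)
10 | (2R,3S)‑6‑bromo‑2‑(3,4‑dimethoxyphenyl)‑3‑(3,5‑dimethoxyphenyl)‑4‑methoxy‑2,3‑dihydro‑1‑benzofuran (cis) | COc1cc(OC)cc([C@H]2c3c(OC)cc(Br)cc3O[C@H]2c2ccc(OC)c(OC)c2)c1 | intermediate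
11 | 4‑ethenyl‑1,2‑dimethoxybenzene | C=Cc1ccc(OC)c(OC)c1 | starting material
12 | (2R,3S)‑2‑(3,4‑dimethoxyphenyl)‑3‑(3,5‑dimethoxyphenyl)‑6‑[(E)‑2‑(3,4‑dimethoxyphenyl)ethenyl]‑4‑methoxy‑2,3‑dihydro‑1‑benzofuran (cis) | COc1cc(OC)cc([C@H]2c3c(OC)cc(/C=C/c4ccc(OC)c(OC)c4)cc3O[C@H]2c2ccc(OC)c(OC)c2)c1 | intermediate
13 | (2R,3S)‑2‑(3,4‑dihydroxyphenyl)‑3‑(3,5‑dihydroxyphenyl)‑6‑[(E)‑2‑(3,4‑dihydroxyphenyl)ethenyl]‑2,3‑dihydro‑1‑benzofuran‑4‑ol (cis) | Oc1cc(O)cc([C@H]2c3c(O)cc(/C=C/c4ccc(O)c(O)c4)cc3O[C@H]2c2ccc(O)c(O)c2)c1 | intermediate (not isolated)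
14 | (2S,3S)‑2‑(3,4‑dihydroxyphenyl)‑3‑(3,5‑dihydroxyphenyl)‑6‑[(E)‑2‑(3,4‑dihydroxyphenyl)ethenyl]‑2,3‑dihydro‑1‑benzofuran‑4‑ol (trans) | Oc1cc(O)cc([C@H]2c3c(O)cc(/C=C/c4ccc(O)c(O)c4)cc3O[C@@H]2c2ccc(O)c(O)c2)c1 | target

## Step count and risks

Total step count: 8. Longest linear sequence: 8 steps (1 → 14); compounds 2, 6 and 11 are bought.

**Step 5 (hydrazone formation).** The di‑ortho‑alkoxy benzophenone may condense sluggishly or give azine. The fallback sets out from 7 and comes back to the route at 8. Lawesson's reagent (toluene, 110 °C) converts the ketone into {4‑bromo‑2‑[(3,4‑dimethoxyphenyl)methoxy]‑6‑methoxyphenyl}(3,5‑dimethoxyphenyl)methanethione F1. Its far more electrophilic C=S group then condenses with N2H4·H2O (THF/EtOH, 0 °C to rt), with loss of hydrogen sulfide, to give 8.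

**Step 6 (carbene C–H insertion).** The extra ortho methoxy group may lower ee or dr, or divert the carbene to azine or OCH3 insertion. The fallback sets out from 7 and comes back to the route at 14; it replaces carbene chemistry by benzofuran formation, ionic hydrogenation and resolution. t‑Bu‑P4 (toluene, 100 °C) deprotonates the benzylic ether CH2, which adds to the ketone and loses water to give 6‑bromo‑2‑(3,4‑dimethoxyphenyl)‑3‑(3,5‑dimethoxyphenyl)‑4‑methoxy‑1‑benzofuran F2. Et3SiH/TFA (CH2Cl2, 0 °C to rt) reduces it through the C2 oxocarbenium ion to the racemic trans‑dihydrobenzofuran. Preparative chiral SFC separates this into (2S,3S)‑6‑bromo‑2‑(3,4‑dimethoxyphenyl)‑3‑(3,5‑dimethoxyphenyl)‑4‑methoxy‑2,3‑dihydro‑1‑benzofuran F3 and the discarded (2R,3R)‑6‑bromo‑2‑(3,4‑dimethoxyphenyl)‑3‑(3,5‑dimethoxyphenyl)‑4‑methoxy‑2,3‑dihydro‑1‑benzofuran F4. Heck coupling of F3 with 11 under the step 7 conditions gives (2S,3S)‑2‑(3,4‑dimethoxyphenyl)‑3‑(3,5‑dimethoxyphenyl)‑6‑[(E)‑2‑(3,4‑dimethoxyphenyl)ethenyl]‑4‑methoxy‑2,3‑dihydro‑1‑benzofuran F5. BBr3 as in step 8, with no epimerisation needed, then gives 14.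

**Step 8 (sevenfold demethylation with C2 epimerisation).** The stilbene and the catechols may not survive BBr3, the cis/trans equilibration may be incomplete, or C3 may erode through an elimination pathway. The fallback sets out from 10 and comes back to the route at 14; it moves the demethylation ahead of the stilbene and finishes with acetate protection. BBr3 (CH2Cl2, −78 °C to rt) on 10 gives first the cis pentaphenol (2R,3S)‑6‑bromo‑2‑(3,4‑dihydroxyphenyl)‑3‑(3,5‑dihydroxyphenyl)‑2,3‑dihydro‑1‑benzofuran‑4‑ol F6, which epimerises in the flask to the trans pentaphenol (2S,3S)‑6‑bromo‑2‑(3,4‑dihydroxyphenyl)‑3‑(3,5‑dihydroxyphenyl)‑2,3‑dihydro‑1‑benzofuran‑4‑ol F7. Ac2O/pyridine gives (2S,3S)‑6‑bromo‑2‑(3,4‑diacetoxyphenyl)‑3‑(3,5‑diacetoxyphenyl)‑2,3‑dihydro‑1‑benzofuran‑4‑yl acetate F8. Heck coupling with commercial 4‑ethenyl‑1,2‑phenylene diacetate (Pd(OAc)2, P(o‑tol)3, Et3N, DMF, 90 °C) gives (2S,3S)‑2‑(3,4‑diacetoxyphenyl)‑3‑(3,5‑diacetoxyphenyl)‑6‑[(E)‑2‑(3,4‑diacetoxyphenyl)ethenyl]‑2,3‑dihydro‑1‑benzofuran‑4‑yl acetate F9. K2CO3 in degassed MeOH at 0 °C removes the acetates to give 14.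

## Further compounds

F1 | step 5 | {4‑bromo‑2‑[(3,4‑dimethoxyphenyl)methoxy]‑6‑methoxyphenyl}(3,5‑dimethoxyphenyl)methanethione | COc1cc(OC)cc(C(=S)c2c(OCc3ccc(OC)c(OC)c3)cc(Br)cc2OC)c1
F2 | step 6 | 6‑bromo‑2‑(3,4‑dimethoxyphenyl)‑3‑(3,5‑dimethoxyphenyl)‑4‑methoxy‑1‑benzofuran | COc1cc(OC)cc(-c2c(-c3ccc(OC)c(OC)c3)oc3cc(Br)cc(OC)c23)c1
F3 | step 6 | (2S,3S)‑6‑bromo‑2‑(3,4‑dimethoxyphenyl)‑3‑(3,5‑dimethoxyphenyl)‑4‑methoxy‑2,3‑dihydro‑1‑benzofuran | COc1cc(OC)cc([C@H]2c3c(OC)cc(Br)cc3O[C@@H]2c2ccc(OC)c(OC)c2)c1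
F4 | step 6 | (2R,3R)‑6‑bromo‑2‑(3,4‑dimethoxyphenyl)‑3‑(3,5‑dimethoxyphenyl)‑4‑methoxy‑2,3‑dihydro‑1‑benzofuran | COc1cc(OC)cc([C@@H]2c3c(OC)cc(Br)cc3O[C@H]2c2ccc(OC)c(OC)c2)c1
F5 | step 6 | (2S,3S)‑2‑(3,4‑dimethoxyphenyl)‑3‑(3,5‑dimethoxyphenyl)‑6‑[(E)‑2‑(3,4‑dimethoxyphenyl)ethenyl]‑4‑methoxy‑2,3‑dihydro‑1‑benzofuran | COc1cc(OC)cc([C@H]2c3c(OC)cc(/C=C/c4ccc(OC)c(OC)c4)cc3O[C@@H]2c2ccc(OC)c(OC)c2)c1
F6 | step 8 | (2R,3S)‑6‑bromo‑2‑(3,4‑dihydroxyphenyl)‑3‑(3,5‑dihydroxyphenyl)‑2,3‑dihydro‑1‑benzofuran‑4‑ol | Oc1cc(O)cc([C@H]2c3c(O)cc(Br)cc3O[C@H]2c2ccc(O)c(O)c2)c1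
F7 | step 8 | (2S,3S)‑6‑bromo‑2‑(3,4‑dihydroxyphenyl)‑3‑(3,5‑dihydroxyphenyl)‑2,3‑dihydro‑1‑benzofuran‑4‑ol | Oc1cc(O)cc([C@H]2c3c(O)cc(Br)cc3O[C@@H]2c2ccc(O)c(O)c2)c1
F8 | step 8 | (2S,3S)‑6‑bromo‑2‑(3,4‑diacetoxyphenyl)‑3‑(3,5‑diacetoxyphenyl)‑2,3‑dihydro‑1‑benzofuran‑4‑yl acetate | CC(=O)Oc1cc(OC(C)=O)cc([C@H]2c3c(OC(C)=O)cc(Br)cc3O[C@@H]2c2ccc(OC(C)=O)c(OC(C)=O)c2)c1
F9 | step 8 | (2S,3S)‑2‑(3,4‑diacetoxyphenyl)‑3‑(3,5‑diacetoxyphenyl)‑6‑[(E)‑2‑(3,4‑diacetoxyphenyl)ethenyl]‑2,3‑dihydro‑1‑benzofuran‑4‑yl acetate | CC(=O)Oc1cc(OC(C)=O)cc([C@H]2c3c(OC(C)=O)cc(/C=C/c4ccc(OC(C)=O)c(OC(C)=O)c4)cc3O[C@@H]2c2ccc(OC(C)=O)c(OC(C)=O)c2)c1
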